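## The problem

The target 17 is a depsidone (an 11H-dibenzo[b,e][1,4]dioxepin-11-one). Rings A and B are joined twice, by the diaryl ether oxygen O5 and by an ester (carbonyl C11 on ring A, oxygen O10 on ring B), so a seven-membered lactone lies between them; ring B also carries a fused 2,2-dimethylchroman-4-one. Depsidone numbering is used for both rings throughout, also in open precursors: ring A is C1–C4, C4a, C11a and ring B is C5a, C6–C9, C9a. There is no stereocentre, so every difficulty is regiochemical. Ring B is hexasubstituted, with four contiguous oxygens of four different kinds (ester O10 on C9a, ether O5 on C5a, free hydroxyl on C6, pyran oxygen on C7), then the ketone carbon on C8 and a methyl group on C9. Ring A has its formyl group on C4, between the C3 hydroxyl and the ether carbon C4a, and two positions ortho to that hydroxyl compete for an electrophile. The aryl ester is opened by hydroxide, alkoxides and amines, the pyranone can unravel by retro-oxa-Michael reaction in strong base, the aldehyde is sensitive to oxidants and the catechol intermediates to air; the aldehyde is therefore best introduced last, and conditions should be neutral or acidic once the lactone exists. The feature that invites the key step is the position of the ester oxygen: C9a is ortho to the ether carbon C5a and para to the oxygenated C7. That is the carbon a nucleophile reaches by conjugate addition when a C6,C7-catechol with an aryloxy group on C5a is oxidised to its ortho-quinone, and the ring A carboxyl group is held by the diaryl ether within reach of that carbon only.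

## Retrosynthesis

**Formyl group (17 ⇒ 16).** The C4–CHO bond is cut first, so the aldehyde never meets an oxidant or an ether-cleaving Lewis acid. In 16 ring B has no free position, so an ortho-formylation of the ring A phenol can only choose between C4 and C2. This is simpler than carrying a masked aldehyde through the diaryl ether coupling, where it would flank the reacting phenol. The forward step must prefer C4.

**Ring A methyl ether (16 ⇒ 15).** The C3 oxygen is carried as a methyl ether up to this point. A free phenol on ring A would be a second nucleophile towards the ortho-quinone of the key step and a second site for O- and C-acylation in the chromanone annulation. The cost is one deprotection, which must spare the lactone and the pyranone.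

**Chromanone (15 ⇒ 12 + 13).** Cutting the C8–C(=O) bond and the O7–C(CH3)2 bond removes the pyranone as 3-methylbut-2-enoic acid 13 and leaves catechol 12. C8 is the only unsubstituted carbon of ring B and lies ortho to the C7 hydroxyl, so acylation to enone 14 and oxa-Michael closure can give one chromanone only. Placing the acyl group on C8 earlier would close the pyranone before the catechol is needed for the key step.

**Lactone through the ester oxygen–aryl bond (12 ⇒ 11 ⇒ 10).** The usual depsidone cut, O10–C11, requires a ring B with four oxygens that are each protected differently. Cutting O10–C9a instead leaves acid 10, whose ring B is a plain 3-aryloxy-5-methylcatechol with hydrogen on C9a. That is one oxygen fewer, with nothing to differentiate, and both catechol hydroxyls of 12 emerge free, as the annulation and the target need. The forward reaction requires that ortho-quinone 11 accept its own carboxyl group at C9a faster than it reacts with anything else. Both carbons of the attacked double bond lie in the new ring, so the closure is 7-endo-trig.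

**Unmasking (10 ⇒ 9 ⇒ 8).** The catechol is stored as its dibenzyl ether and the acid as its methyl ester. Benzyl is chosen because hydrogenolysis is neutral and orthogonal to the ring A methyl ether. The ester is hydrolysed first, while the catechol is still protected from hot alkali and air.

**Diaryl ether (8 ⇒ 5 + 7).** The C5a–O5 bond is cut rather than C4a–O5, because this puts the halide on the ring available as a bromovanillin and the phenol on the orsellinate. Both fragments are single rings with every substituent already in place. The coupling has to cope with an ortho-alkoxy aryl bromide and an ortho-ester phenol.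

**Fragments (5 ⇒ 4 ⇒ 3 ⇒ 2 ⇒ 1; 7 ⇒ 6).** Bromide 5 follows from 5-bromovanillin 1 by exchanging the methyl ether for benzyl ethers (2, 3) and reducing the formyl group to methyl through hydrazone 4; the bromine of the commercial material marks C5a. Phenol 7 is the 4-O-methyl ether of methyl orsellinate 6, formed selectively because the other hydroxyl is hydrogen-bonded to the ester.

## Roads not taken

**Alternative 1:** Ring A is built by a rhodium-catalysed (2+2+2) cyclotrimerisation instead of being taken from an arene.
- **Cut and key step:** The C1–C2, C3–C4 and C4a–C11a bonds are cut. Diyne A2 is a finished ring B chromanone with a but-2-ynoate ester on O10 and a 3,3-diethoxyprop-1-ynyl ether on O5. [Rh(cod)2]BF4 with BINAP (monovalent rhodium) would join it with ethoxyacetylene A3 to give A1, the target with the C3 hydroxyl as ethyl ether, the formyl group as diethyl acetal and the C6 hydroxyl as methyl ether. Ring A and the lactone close together.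
- **Merits:** The formyl carbon is placed by construction, so the C4/C2 question of the chosen plan's last step does not arise, and the step is highly convergent. In both respects this road is better.
- **Weak points:** A2 presupposes a ring B with four oxygens already in place and differentiated, which is the problem the chosen plan solves in its key step. Aryl alkynyl ethers are hydrolytically fragile. The two tethered alkynes are linked through a catechol unit and must close a seven-membered ring together with the arene, a tether length where cyclotrimerisation is far less reliable than for five- and six-membered cases. A3 must enter with its ethoxy carbon next to the acetal-bearing alkyne carbon, the more hindered orientation.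
- **Comparison:** The chosen plan offsets its formylation risk with a much shorter approach to ring B from commercial arenes.

**Alternative 2:** Ring B is grown from a four-membered ring.
- **Cut and key step:** The C9–C9a bond is cut. Cyclobutenone A5 carries the ring A aryloxy group, a methoxy group, a tertiary hydroxyl and a prop-1-enyl group. On heating it would undergo four-electron ring opening, 6π-electrocyclisation and tautomerisation to hydroquinone A4, with free hydroxyls on C9a and C7, a methoxy group on C6 and the ring A ester in place.
- **Merits:** The four oxygens of ring B arise in fixed positions, and A4 would be lactonised through its C9a hydroxyl by ordinary ester formation. The lactone closure therefore rests on firmer precedent than the key step chosen here; on that point this road is the safer one.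
- **Weak points:** A5 needs an unsymmetrical squarate carrying the hindered, hydrogen-bonded phenol oxygen of ring A. A propenyl-metal reagent must then choose one of two similar carbonyl groups and spare the ring A ester. The C6 and C3 methyl ethers must be distinguished at the end. The sequence is several steps longer before ring B exists.
- **Comparison:** The chosen plan is shorter and uses commercial arenes, and it keeps a classical lactonisation in reserve as the fallback for its key step.

**Alternative 3:** The formyl carbon and the C6 oxygen are joined from the start as a benzyl aryl ether, and this tether holds the two rings.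
- **Cut and key step:** The C4a–O5 bond is cut. The ten-membered macrocycle A7 is held together by the lactone ester and by the C4–CH2–O6 ether. CuI (monovalent copper) with N,N-dimethylglycine and Cs2CO3 would couple the C5a phenol with the C4a bromide across the ring to give A6, in which the depsidone lactone is fused to a temporary dioxepine. Oxidative cleavage of the benzylic ether would then release aldehyde and phenol together.
- **Merits:** The formyl group is placed with no regiochemical question, the hindered diaryl ether coupling becomes intramolecular, and one tether masks two groups. On the first point this road is better than the chosen plan.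
- **Weak points:** A7 requires a hexasubstituted ring A bromide, a ring B with all four oxygens differentiated beforehand, a macrocyclisation between two hindered partners, and a transannular coupling at two doubly ortho-substituted carbons.
- **Comparison:** The chosen plan is far shorter. It borrows the tether idea as the fallback for its own formylation step, where A6 reappears.

Key step: step 8

Assumption: in step 6 acyl–oxygen cleavage is assumed, so the hydroxyl oxygen of the carboxyl group of 9 is counted as coming from hydroxide.

## Steps

Step 1
Reactants: 1 5-bromovanillin (3-bromo-4-hydroxy-5-methoxybenzaldehyde)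
Product: 2 3-bromo-4,5-dihydroxybenzaldehyde
Conditions: BBr3, CH2Cl2, −78 °C → rt; then H2O
Reagents that add atoms: none
Why: Lewis-acid demethylation of an aryl methyl ether: bromide attacks the boron-activated methyl group, and aldehyde and aryl bromide are returned unchanged after aqueous work-up.

Step 2
Reactants: 2 3-bromo-4,5-dihydroxybenzaldehyde
Product: 3 3,4-bis(benzyloxy)-5-bromobenzaldehyde
Conditions: BnBr, K2CO3, DMF, 60 °C
Reagents that add atoms: benzyl bromide, BrCc1ccccc1
Why: Williamson etherification of both phenols; benzyl is chosen because it later leaves by neutral hydrogenolysis without touching the ring A methyl ether.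

Step 3
Reactants: 3 3,4-bis(benzyloxy)-5-bromobenzaldehyde
Product: 5 1,2-bis(benzyloxy)-3-bromo-5-methylbenzene, via hydrazone 4 (not isolated)
Conditions: N2H4·H2O, KOH, diethylene glycol, 130 °C → 195 °C
Reagents that add atoms: none
Why: Wolff–Kishner reduction in the Huang-Minlon modification: hydrazone 4 loses N2 in hot alkali to leave the methyl group; aryl bromide and benzyl ethers are stable to base.

Step 4
Reactants: 6 methyl orsellinate (methyl 2,4-dihydroxy-6-methylbenzoate)
Product: 7 methyl 2-hydroxy-4-methoxy-6-methylbenzoate
Conditions: MeI (1.1 equiv), K2CO3, acetone, reflux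
Reagents that add atoms: iodomethane, CI
Why: Williamson methylation selective for the C4 hydroxyl, because the C2 hydroxyl is hydrogen-bonded to the ester carbonyl and much less nucleophilic.

Step 5
Reactants: 5 1,2-bis(benzyloxy)-3-bromo-5-methylbenzene; 7 methyl 2-hydroxy-4-methoxy-6-methylbenzoate
Product: 8 methyl 2-[2,3-bis(benzyloxy)-5-methylphenoxy]-4-methoxy-6-methylbenzoate
Conditions: CuI, N,N-dimethylglycine hydrochloride, Cs2CO3, dioxane, 105 °C
Reagents that add atoms: none
Why: Ullmann diaryl ether synthesis (copper-catalysed C–O coupling with an amino acid ligand), a variant suited to electron-rich, ortho-substituted aryl bromides; one phenol and one aryl halide are present, so only one ether can form.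

Step 6
Reactants: 8 methyl 2-[2,3-bis(benzyloxy)-5-methylphenoxy]-4-methoxy-6-methylbenzoate
Product: 9 2-[2,3-bis(benzyloxy)-5-methylphenoxy]-4-methoxy-6-methylbenzoic acid
Conditions: KOH, DMSO–H2O, 90 °C; then aq. HCl, 0 °C
Reagents that add atoms: potassium hydroxide, [K+].[OH-]
Why: Saponification of a 2,6-disubstituted benzoate, which needs hot KOH in aqueous DMSO; the ethers are inert, and hydrolysis precedes debenzylation so that no free catechol meets hot base.

Step 7
Reactants: 9 2-[2,3-bis(benzyloxy)-5-methylphenoxy]-4-methoxy-6-methylbenzoic acid
Product: 10 2-(2,3-dihydroxy-5-methylphenoxy)-4-methoxy-6-methylbenzoic acid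
Conditions: H2 (1 atm), Pd/C, EtOAc–MeOH, rt
Reagents that add atoms: none
Why: Hydrogenolysis of both benzyl ethers under neutral conditions frees the catechol and keeps the ring A methyl ether; without acid, the 2-aryloxybenzoic acid is not activated towards Friedel–Crafts closure to a xanthone.

Step 8
Reactants: 10 2-(2,3-dihydroxy-5-methylphenoxy)-4-methoxy-6-methylbenzoic acid
Product: 12 6,7-dihydroxy-3-methoxy-1,9-dimethyl-11H-dibenzo[b,e][1,4]dioxepin-11-one, via ortho-quinone 11 (not isolated)
Conditions: Ag2O (1.1 equiv), Na2SO4, THF–Et2O (0.005 M), 0 °C → rt, dark; filter; CF3CO2H (10 mol %), rt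
Reagents that add atoms: none
Why: Proposed new method: Ag2O oxidises catechol 10 to ortho-quinone 11 (the standard two-electron oxidation of catechols), and the ring A carboxyl group, held by the diaryl ether over the C5a=C9a double bond, adds in conjugate fashion to C9a (β to the C6 carbonyl), after which enolisation restores the catechol with O10 in place. The closest known reactions are the oxidative lactonisation of catechol carboxylic acids through ortho-quinone conjugate addition (five- and six-membered lactones) and the Thiele–Winter acetoxylation of quinones; a seven-membered aryl ester has not been closed in this way. The closure is 7-endo-trig, because both carbons of the attacked double bond lie in the new ring, a geometrically favourable mode. No stereocentre is formed. Site selectivity among C9a, C8 and C9 is needed: the tether reaches only C9a, C9 carries the methyl group and could not rearomatise, and attack at C8 is possible only between molecules, which high dilution suppresses. The aryloxy group on C5a pushes electron density onto C9a, so the step relies on acid activation of the quinone carbonyl and on intramolecular delivery; a kinetically easier 6-exo attack at C5a would give a spiro ortho-quinol ester that cannot aromatise and should revert or pass on by acid-promoted 1,2-acyloxy shift to the same lactone. Ring A is kept as its methyl ether so that no phenol competes as nucleophile or reductant, and the silver is filtered off before the acid is added so that 12 does not stay in contact with the oxidant.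

Step 9
Reactants: 12 6,7-dihydroxy-3-methoxy-1,9-dimethyl-11H-dibenzo[b,e][1,4]dioxepin-11-one; 13 3-methylbut-2-enoic acid
Product: 15 ring A methyl ether of the deformyl target (6-hydroxy-3-methoxy-1,9-dimethyldepsidone with a 2,2-dimethyl-2,3-dihydropyran-4-one ring fused at C7–C8; ring oxygen on C7; ketone carbon on C8), via aryl enone 14 (not isolated)
Conditions: BF3·OEt2, 75 °C
Reagents that add atoms: none
Why: Friedel–Crafts/Fries-type acylation of the phenol by the unsaturated acid under BF3·OEt2 at C8, the only free ring B position (ortho to the C7 hydroxyl, para to O5), then oxa-Michael closure of the C7 hydroxyl onto enone 14 (6-endo-trig); this is the usual one-pot route to 2,2-dimethylchroman-4-ones from pyrogallol-type phenols. Ring A is an anisole deactivated by the lactone carbonyl and cannot enter by O-acylation, so it should stay untouched.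

Step 10
Reactants: 15 ring A methyl ether of the deformyl target
Product: 16 deformyl target (3,6-dihydroxy-1,9-dimethyldepsidone with a 2,2-dimethyl-2,3-dihydropyran-4-one ring fused at C7–C8; ring oxygen on C7; ketone carbon on C8)
Conditions: BBr3, CH2Cl2, −78 °C → 0 °C; then H2O
Reagents that add atoms: none
Why: BBr3 cleavage of the aryl methyl ether; aryl esters and the cyclic aryl tert-alkyl ether of a chromanone tolerate the reagent at low temperature, and any pyranone opened to the enone recloses on work-up.

Step 11
Reactants: 16 deformyl target
Product: 17 target CNP0271978.0 (4-formyl-3,6-dihydroxy-1,9-dimethyldepsidone with a 2,2-dimethyl-2,3-dihydropyran-4-one ring fused at C7–C8; ring oxygen on C7; ketone carbon on C8)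
Conditions: (CH2)6N4, CF3CO2H, 75 °C; then 3 M aq. HCl, 50 °C
Reagents that add atoms: hexamethylenetetramine, C1N2CN3CN1CN(C2)C3; water, O
Why: Duff formylation (aminomethylation ortho to the phenol by protonated hexamethylenetetramine, internal redox to the iminium ion, hydrolysis). Ring B has no free position, and on ring A the position C4 between the hydroxyl and O5 is expected to react before C2, as in resorcylic carbonyl compounds and 7-hydroxychroman-4-ones, the more so because C2 is flanked by the C1 methyl group.

## Compound list

1 | 5-bromovanillin (3-bromo-4-hydroxy-5-methoxybenzaldehyde) | COc1cc(C=O)cc(Br)c1O | starting material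
2 | 3-bromo-4,5-dihydroxybenzaldehyde | O=Cc1cc(O)c(O)c(Br)c1 | intermediate
3 | 3,4-bis(benzyloxy)-5-bromobenzaldehyde | O=Cc1cc(Br)c(OCc2ccccc2)c(OCc2ccccc2)c1 | intermediate
4 | (E)-hydrazone of 3,4-bis(benzyloxy)-5-bromobenzaldehyde | N/N=C/c1cc(Br)c(OCc2ccccc2)c(OCc2ccccc2)c1 | intermediate
5 | 1,2-bis(benzyloxy)-3-bromo-5-methylbenzene | Cc1cc(Br)c(OCc2ccccc2)c(OCc2ccccc2)c1 | intermediate
6 | methyl orsellinate (methyl 2,4-dihydroxy-6-methylbenzoate) | COC(=O)c1c(C)cc(O)cc1O | starting material
7 | methyl 2-hydroxy-4-methoxy-6-methylbenzoate | COC(=O)c1c(C)cc(OC)cc1O | intermediate
8 | methyl 2-[2,3-bis(benzyloxy)-5-methylphenoxy]-4-methoxy-6-methylbenzoate | COC(=O)c1c(C)cc(OC)cc1Oc1cc(C)cc(OCc2ccccc2)c1OCc1ccccc1 | intermediate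
9 | 2-[2,3-bis(benzyloxy)-5-methylphenoxy]-4-methoxy-6-methylbenzoic acid | OC(=O)c1c(C)cc(OC)cc1Oc1cc(C)cc(OCc2ccccc2)c1OCc1ccccc1 | intermediate
10 | 2-(2,3-dihydroxy-5-methylphenoxy)-4-methoxy-6-methylbenzoic acid | OC(=O)c1c(C)cc(OC)cc1Oc1cc(C)cc(O)c1O | intermediate
11 | 4-methoxy-6-methyl-2-[(3-methyl-5,6-dioxocyclohexa-1,3-dien-1-yl)oxy]benzoic acid (ortho-quinone) | OC(=O)c1c(C)cc(OC)cc1OC1=CC(C)=CC(=O)C1=O | intermediate
12 | 6,7-dihydroxy-3-methoxy-1,9-dimethyl-11H-dibenzo[b,e][1,4]dioxepin-11-one | Cc1cc(OC)cc2c1C(=O)Oc1c(C)cc(O)c(O)c1O2 | intermediate
13 | 3-methylbut-2-enoic acid | CC(C)=CC(O)=O | starting material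
14 | 6,7-dihydroxy-3-methoxy-1,9-dimethyl-8-(3-methylbut-2-enoyl)-11H-dibenzo[b,e][1,4]dioxepin-11-one | Cc1cc(OC)cc2c1C(=O)Oc1c(C)c(C(=O)C=C(C)C)c(O)c(O)c1O2 | intermediate
15 | ring A methyl ether of the deformyl target (6-hydroxy-3-methoxy-1,9-dimethyldepsidone, 2,2-dimethyl-2,3-dihydropyran-4-one fused at C7 (O) and C8 (C=O)) | Cc1cc(OC)cc2c1C(=O)Oc1c(C)c3c(c(O)c1O2)OC(C)(C)CC3=O | intermediate
16 | deformyl target (3,6-dihydroxy-1,9-dimethyldepsidone, 2,2-dimethyl-2,3-dihydropyran-4-one fused at C7 (O) and C8 (C=O)) | Cc1cc(O)cc2c1C(=O)Oc1c(C)c3c(c(O)c1O2)OC(C)(C)CC3=O | intermediate
17 | CNP0271978.0 (4-formyl-3,6-dihydroxy-1,9-dimethyldepsidone, 2,2-dimethyl-2,3-dihydropyran-4-one fused at C7 (O) and C8 (C=O)) | Cc1cc(O)c(C=O)c2c1C(=O)Oc1c(C)c3c(c(O)c1O2)OC(C)(C)CC3=O | target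

## Step count and least certain steps

Total: 11 steps. Longest linear sequence: 10 steps (from 1 through steps 1–3 and 5–11); step 4 is a one-step branch.

**Step 8 (key step).** The conjugate addition may be too slow, because the aryloxy group on C5a feeds electron density into C9a. Quinone 11 would then be lost by intermolecular attack at C8, by Diels–Alder dimerisation or by addition of the water formed in the oxidation. Redox exchange between 11 and 12 may also over-oxidise the product; a dithionite wash would reverse this.

Fallback by known chemistry, from ester 8 back to 12. Electrophilic bromination (NBS, MeCN, 0 °C) of the electron-rich ring B, para to the C7 benzyloxy group, should give methyl 2-[2,3-bis(benzyloxy)-6-bromo-5-methylphenoxy]-4-methoxy-6-methylbenzoate F1; any C8 bromide would be removed at this stage. Palladium-catalysed hydroxylation of the aryl bromide (Pd2(dba)3, tBuXPhos, KOH, dioxane–H2O, 100 °C), continued in the same alkaline medium until the ester is hydrolysed, gives 2-[2,3-bis(benzyloxy)-6-hydroxy-5-methylphenoxy]-4-methoxy-6-methylbenzoic acid F2. Carbodiimide lactonisation (DCC, CH2Cl2), the classical depsidone closure, gives 6,7-bis(benzyloxy)-3-methoxy-1,9-dimethyl-11H-dibenzo[b,e][1,4]dioxepin-11-one F3, and hydrogenolysis (H2, Pd/C) gives 12.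

**Step 5.** Both partners are poor: the bromide is electron-rich and ortho-substituted, and the phenoxide is chelated by its ester. Oxidative addition and ligand exchange at copper may stall, and hydrodebromination of 5 may take over.

Fallback, from 5 back to 8. Bromine–lithium exchange (n-BuLi, THF, −78 °C), B(OiPr)3 and aqueous acid give [2,3-bis(benzyloxy)-5-methylphenyl]boronic acid F4. This is joined to 7 by Chan–Lam coupling (Cu(OAc)2, pyridine, 4 Å molecular sieves, CH2Cl2, air, rt), an oxidative C–O coupling that runs at room temperature and does not depend on oxidative addition of an aryl halide.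

**Step 9.** Acyl transfer may not stay on ring B: the acylating species could attack the anisole ring A at C2 or C4. The unsaturated acid could also alkylate C8 through its tertiary cation and lactonise, the dihydrocoumarin mode of reaction.

Fallback, from 12 back to 15. Acylation of the less hindered C7 hydroxyl (3-methylbut-2-enoyl chloride, pyridine, CH2Cl2, −20 °C) gives 6-hydroxy-3-methoxy-1,9-dimethyl-11-oxo-11H-dibenzo[b,e][1,4]dioxepin-7-yl 3-methylbut-2-enoate F5. Photo-Fries rearrangement (254 nm, benzene) moves the acyl group within the solvent cage to C8, the only free ortho position, to give enone 14, which closes to 15 with a trace of Et3N.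

**Step 11.** Site selectivity between the two positions ortho to the C3 hydroxyl may be poor (C4 wanted, C2 not), and double formylation is possible.

Fallback, from 15 back to 17. It delivers the carbon from the C6 oxygen, so only C4 can be reached, and it also bypasses step 10. Alkylation of the C6 hydroxyl (ClCH2SMe, Cs2CO3, NaI, DMF) gives the methylthiomethyl ether of 15 F6. A thiophile (dimethyl(methylthio)sulfonium tetrafluoroborate, CH2Cl2, 0 °C) converts it into the aryloxymethyl cation, which alkylates C4 intramolecularly to give the dioxepine-bridged depsidone F7 (the same compound as A6). DDQ in wet CH2Cl2 oxidises the benzylic ether carbon to a hemiacetal, which collapses to the 4-formyl-3-methoxy compound F8 with the C6 hydroxyl free. BCl3 (CH2Cl2, −20 °C) removes the methyl ether next to the aldehyde by chelation-assisted cleavage and gives 17.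

## Further compounds

F1 | step 8 | methyl 2-[2,3-bis(benzyloxy)-6-bromo-5-methylphenoxy]-4-methoxy-6-methylbenzoate | COC(=O)c1c(C)cc(OC)cc1Oc1c(Br)c(C)cc(OCc2ccccc2)c1OCc1ccccc1
F2 | step 8 | 2-[2,3-bis(benzyloxy)-6-hydroxy-5-methylphenoxy]-4-methoxy-6-methylbenzoic acid | OC(=O)c1c(C)cc(OC)cc1Oc1c(O)c(C)cc(OCc2ccccc2)c1OCc1ccccc1
F3 | step 8 | 6,7-bis(benzyloxy)-3-methoxy-1,9-dimethyl-11H-dibenzo[b,e][1,4]dioxepin-11-one | Cc1cc(OC)cc2c1C(=O)Oc1c(C)cc(OCc3ccccc3)c(OCc3ccccc3)c1O2
F4 | step 5 | [2,3-bis(benzyloxy)-5-methylphenyl]boronic acid | Cc1cc(B(O)O)c(OCc2ccccc2)c(OCc2ccccc2)c1
F5 | step 9 | 6-hydroxy-3-methoxy-1,9-dimethyl-11-oxo-11H-dibenzo[b,e][1,4]dioxepin-7-yl 3-methylbut-2-enoate | Cc1cc(OC)cc2c1C(=O)Oc1c(C)cc(OC(=O)C=C(C)C)c(O)c1O2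
F6 | step 11 | 6-O-methylthiomethyl ether of 15 | Cc1cc(OC)cc2c1C(=O)Oc1c(C)c3c(c(OCSC)c1O2)OC(C)(C)CC3=O
F7 | step 11 | dioxepine-bridged depsidone (C4–CH2–O6 bridge; 3-methoxy; chromanone fused at C7–C8) | Cc1cc(OC)c2c3c1C(=O)Oc1c(C)c4c(c(c1O3)OC2)OC(C)(C)CC4=O
F8 | step 11 | 3-O-methyl ether of the target (4-formyl-6-hydroxy-3-methoxy compound) | Cc1cc(OC)c(C=O)c2c1C(=O)Oc1c(C)c3c(c(O)c1O2)OC(C)(C)CC3=O
A1 | alternative 1 | target with C3 hydroxyl as ethyl ether, formyl as diethyl acetal and C6 hydroxyl as methyl ether | Cc1cc(OCC)c(C(OCC)OCC)c2c1C(=O)Oc1c(C)c3c(c(OC)c1O2)OC(C)(C)CC3=O
A2 | alternative 1 | ring B chromanone diyne (but-2-ynoate on O10, 3,3-diethoxyprop-1-ynyl ether on O5, methyl ether on O6) | CC#CC(=O)Oc1c(C)c2c(c(OC)c1OC#CC(OCC)OCC)OC(C)(C)CC2=O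
A3 | alternative 1 | ethoxyacetylene | CCOC#C
A4 | alternative 2 | methyl 2-(2,5-dihydroxy-6-methoxy-3-methylphenoxy)-4-methoxy-6-methylbenzoate | COC(=O)c1c(C)cc(OC)cc1Oc1c(O)c(C)cc(O)c1OC
A5 | alternative 2 | methyl 2-{[3-hydroxy-2-methoxy-4-oxo-3-[(E)-prop-1-en-1-yl]cyclobut-1-en-1-yl]oxy}-4-methoxy-6-methylbenzoate (racemic) | COC(=O)c1c(C)cc(OC)cc1OC1=C(OC)C(O)(/C=C/C)C1=O
A6 | alternative 3 | tether-bridged depsidone (lactone fused to a temporary dioxepine) | Cc1cc(OC)c2c3c1C(=O)Oc1c(C)c4c(c(c1O3)OC2)OC(C)(C)CC4=O
A7 | alternative 3 | ten-membered macrocyclic bromo phenol (ester and C4–CH2–O6 ether links; bromide on C4a; hydroxyl on C5a) | Cc1cc(OC)c2c(Br)c1C(=O)Oc1c(C)c3c(c(c1O)OC2)OC(C)(C)CC3=O
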